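**Retrosynthetic overview**

1. Succinimide ring (formed last): Pt-catalysed nitrile hydration and N-acyl transfer within an Evans syn-aldol adduct; the aldol (C12–C13) sets C12 and C13 on a bicyclic C12 aldehyde.
2. C7 acetate: allylic oxidation of the C8(17) alkene (7α-OH), then Mitsunobu inversion with AcOH.
3. Rings A and B together: an acyclic (2R,3R)-2,4-dichloro-3-ol is triflated; the C3 triflate leaves with participation of the C4 chloride, the chloronium ion is opened by the C5=C10 alkene (ring A), and the C10 cation is trapped by a C9 allylsilane (ring B). This gives the 2α,3β-dichloride, C5, C9, C10 and the exocyclic alkene in one operation.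
4. Dichloro alcohol: enamine-catalysed α-chlorination of a dienal (C2), Corey–Chaykovsky epoxidation with a sulfonium isopropylide (C3, anti), HCl opening at C4.
5. Dienal: two Johnson–Claisen rearrangements (both trisubstituted alkenes) from 3-silyloxypropanal and a 2-lithioallylsilane.

Assumption: decalin positions follow labdane numbering (C1–C10 ring carbons; C11 and C12 side chain; C17 exocyclic CH2; α = lower face, β = upper face), and the acyclic precursors carry the same atom labels in the Why lines.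

**Route**

Step 1
Reactants: 1 3-[(tert-butyldimethylsilyl)oxy]propanal; 2 (2-bromoprop-2-en-1-yl)trimethylsilane
Product: 4 rac-5-[(tert-butyldimethylsilyl)oxy]-2-[(trimethylsilyl)methyl]pent-1-en-3-ol, via 2-lithioallylsilane 3 (not isolated)
Conditions: 2, t-BuLi (2 equiv), Et2O, −78 °C; then 1, −78 → 0 °C; H2O
Reagents that add atoms: none
Why: Br–Li exchange gives the 2-lithioallylsilane, which adds 1,2 to the aldehyde (organolithium carbonyl addition); the carbinol centre is racemic and is erased in step 2.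

Step 2
Reactants: 4; 5 triethyl orthoacetate
Product: 7 ethyl (4Z)-7-[(tert-butyldimethylsilyl)oxy]-4-[(trimethylsilyl)methyl]hept-4-enoate, via allyl ketene acetal 6 (not isolated)
Conditions: MeC(OEt)3, EtCO2H (cat.), 140 °C, −EtOH
Reagents that add atoms: none
Why: Johnson–Claisen rearrangement through a chair transition state with the CH2CH2OTBS group equatorial puts C11 cis to CH2SiMe3 on the C8=C9 alkene (4Z), the geometry that later gives the equatorial C9 side chain.

Step 3
Reactants: 7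
Product: 8 (4Z)-7-[(tert-butyldimethylsilyl)oxy]-4-[(trimethylsilyl)methyl]hept-4-enal
Conditions: i-Bu2AlH, CH2Cl2, −78 °C; aq. potassium sodium tartrate
Reagents that add atoms: none
Why: partial ester reduction stops at the aldehyde because the tetrahedral aluminium hemiacetal is stable at −78 °C; silyl groups and the alkene are untouched.

Step 4
Reactants: 8; 9 isopropenylmagnesium bromide
Product: 10 rac-(6Z)-9-[(tert-butyldimethylsilyl)oxy]-2-methyl-6-[(trimethylsilyl)methyl]nona-1,6-dien-3-ol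
Conditions: CH2=C(CH3)MgBr, THF, −78 → 0 °C
Reagents that add atoms: none
Why: Grignard 1,2-addition gives the 2-methylallylic alcohol needed for the second Claisen step; its racemic carbinol centre is erased in step 5.

Step 5
Reactants: 10; 5 triethyl orthoacetate
Product: 12 ethyl (4E,8Z)-11-[(tert-butyldimethylsilyl)oxy]-4-methyl-8-[(trimethylsilyl)methyl]undeca-4,8-dienoate, via allyl ketene acetal 11 (not isolated)
Conditions: MeC(OEt)3, EtCO2H (cat.), 140 °C, −EtOH
Reagents that add atoms: none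
Why: second Johnson–Claisen rearrangement; the chair transition state with the chain equatorial is expected to give the E-configured C10=C5 alkene with high selectivity while adding C1–C3.

Step 6
Reactants: 12
Product: 13 (4E,8Z)-11-[(tert-butyldimethylsilyl)oxy]-4-methyl-8-[(trimethylsilyl)methyl]undeca-4,8-dienal
Conditions: i-Bu2AlH, CH2Cl2, −78 °C; aq. potassium sodium tartrate
Reagents that add atoms: none
Why: partial ester reduction to the C3 aldehyde, as in step 3.

Step 7
Reactants: 13
Product: 14 (2R,4E,8Z)-11-[(tert-butyldimethylsilyl)oxy]-2-chloro-4-methyl-8-[(trimethylsilyl)methyl]undeca-4,8-dienal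
Conditions: NCS, (2S,5S)-2,5-diphenylpyrrolidine (10 mol %), CH2Cl2, 0 °C → rt; used crude and cold
Reagents that add atoms: N-chlorosuccinimide, O=C1CCC(=O)N1Cl
Why: enamine-catalysed enantioselective α-chlorination of the aldehyde; the (2S,5S) catalyst is the enantiomer expected to give the 2R chloride (future C2) by shielding one enamine face, and NCS does not attack the isolated alkenes or the allylsilane under these conditions.

Step 8
Reactants: 14; 15 isopropyldiphenylsulfonium tetrafluoroborate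
Product: 17 (3S)-3-[(1R,3E,7Z)-10-[(tert-butyldimethylsilyl)oxy]-1-chloro-3-methyl-7-[(trimethylsilyl)methyl]deca-3,7-dien-1-yl]-2,2-dimethyloxirane, via sulfonium ylide 16 (not isolated)
Conditions: 15, t-BuLi, THF, −78 °C; then 14, −78 → −40 °C
Reagents that add atoms: none
Why: Corey–Chaykovsky epoxidation; the ylide adds to the α-chloroaldehyde in the Cornforth (C=O anti to C–Cl) arrangement to set the C3–O bond anti to the C2–Cl bond, and the betaine closes at the tertiary carbon with loss of Ph2S.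

Step 9
Reactants: 17
Product: 18 (3R,4R,6E,10Z)-13-[(tert-butyldimethylsilyl)oxy]-2,4-dichloro-2,6-dimethyl-10-[(trimethylsilyl)methyl]trideca-6,10-dien-3-ol
Conditions: HCl (1 M in Et2O), CH2Cl2, −78 → −40 °C; NaHCO3 quench
Reagents that add atoms: hydrogen chloride, Cl
Why: Markovnikov (SN1-like) opening of the protonated trisubstituted epoxide by chloride at the tertiary C4 leaves the C3–O stereocentre untouched, and the low temperature spares the allylsilane and the silyl ether.

Step 10
Reactants: 18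
Product: 21 (2R,3R,5R,9S,10R)-12-[(tert-butyldimethylsilyl)oxy]-2α,3β-dichloro-13,14,15,16-tetranorlabd-8(17)-ene, via triflate 19 (not isolated), via chloronium triflate 20 (not isolated)
Conditions: Tf2O, 2,6-di-tert-butyl-4-methylpyridine, CH2Cl2, −78 °C; then (CF3)2CHOH, −78 → 0 °C
Reagents that add atoms: none
Why: Proposed new method: the secondary C3 triflate ionizes with backside participation of the tertiary C4 chloride (inversion at C3) to a chloronium ion, which the C5=C10 alkene opens at its tertiary carbon anti to chlorine in a chair–chair array with both chlorines equatorial, and the C10 cation is trapped at C9 by the allylsilane with loss of Me3Si+, so rings A and B, the 2α,3β-dichloride, C5, C9, C10 and the C8(17) alkene arise together; the closest known chemistry is halonium-initiated polyene cyclization, the stereospecific solvolysis of β-chloro sulfonates through configurationally stable chloronium ions in (CF3)2CHOH, and allylsilane-terminated cation–olefin cyclization.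

Step 11
Reactants: 21
Product: 22 (2R,3R,5R,7R,9R,10R)-12-[(tert-butyldimethylsilyl)oxy]-2α,3β-dichloro-13,14,15,16-tetranorlabd-8(17)-en-7α-ol
Conditions: SeO2 (0.5 equiv), t-BuOOH, CH2Cl2, 0 °C → rt
Reagents that add atoms: tert-butyl hydroperoxide, CC(C)(C)OO (oxygen source, relayed by selenium dioxide, O=[Se]=O)
Why: Riley allylic oxidation (ene reaction, then [2,3]-sigmatropic shift) removes the axial α hydrogen of the secondary allylic C7 and returns oxygen on the same face, giving the axial 7α-alcohol with the exocyclic alkene in place.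

Step 12
Reactants: 22
Product: 23 (2R,3R,5R,7S,9R,10R)-12-[(tert-butyldimethylsilyl)oxy]-2α,3β-dichloro-13,14,15,16-tetranorlabd-8(17)-en-7β-yl acetate
Conditions: AcOH, PPh3, i-PrO2CN=NCO2i-Pr, toluene, 0 °C → rt
Reagents that add atoms: acetic acid, CC(=O)O
Why: Mitsunobu reaction; acetate displaces the axial oxyphosphonium by SN2 from the open β face, inverting C7 to the equatorial 7β-acetate of the target.

Step 13
Reactants: 23
Product: 24 (2R,3R,5R,7S,9R,10R)-7β-acetoxy-2α,3β-dichloro-13,14,15,16-tetranorlabd-8(17)-en-12-ol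
Conditions: HF·pyridine, THF, 0 °C → rt
Reagents that add atoms: none
Why: fluoride-driven cleavage of the primary silyl ether; the acetate, the alkyl chlorides and the alkene are inert.

Step 14
Reactants: 24
Product: 25 (2R,3R,5R,7S,9R,10R)-7β-acetoxy-2α,3β-dichloro-13,14,15,16-tetranorlabd-8(17)-en-12-al
Conditions: Dess–Martin periodinane, NaHCO3, CH2Cl2, 0 °C → rt
Reagents that add atoms: none
Why: Dess–Martin oxidation under buffered conditions gives the aldehyde without touching the acetate; there is no stereocentre α to the new carbonyl.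

Step 15
Reactants: 26 (R)-4-benzyl-2-oxazolidinone; 27 3-cyanopropanoic acid
Product: 29 (4R)-4-benzyl-3-(3-cyanopropanoyl)oxazolidin-2-one, via mixed anhydride 28 (not isolated)
Conditions: t-BuCOCl, Et3N, THF, −20 °C; then 26, LiCl, rt
Reagents that add atoms: none
Why: N-acylation of the oxazolidinone through the mixed pivalic anhydride (LiCl/Et3N method), which attacks the less hindered acyl group.

Step 16
Reactants: 25; 29
Product: 31 (4R)-4-benzyl-3-[(2R,3S)-2-(cyanomethyl)-3-hydroxy-4-(7β-acetoxy-2α,3β-dichloro-11,12,13,14,15,16-hexanorlabd-8(17)-en-9-yl)butanoyl]oxazolidin-2-one, via boron enolate 30 (not isolated)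
Conditions: 29, n-Bu2BOTf, i-Pr2NEt, CH2Cl2, −78 → 0 °C; then 25, −78 → 0 °C; pH 7 buffer, MeOH, H2O2
Reagents that add atoms: none
Why: Evans syn-aldol reaction; the Z-boron enolate reacts through a Zimmerman–Traxler chair with the (R)-auxiliary dipole-opposed, setting 12S and 13R under reagent control.

Step 17
Reactants: 31
Product: 33 Haterumaimide A, via primary amide 32 (not isolated)
Conditions: [PtH(PMe2OH)(PMe2O)2H] (5 mol %), EtOH/H2O 4:1, 80 °C
Reagents that add atoms: water, O
Why: Ghaffar–Parkins nitrile hydration at neutral pH gives the primary amide, whose nitrogen attacks the activated exocyclic imide carbonyl (5-exo-trig N-acyl transfer) to close the succinimide and release the auxiliary, while the acetate and C13 are not exposed to base.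

**Compound list**

1 | 3-[(tert-butyldimethylsilyl)oxy]propanal | O=CCCO[Si](C)(C)C(C)(C)C | starting material
2 | (2-bromoprop-2-en-1-yl)trimethylsilane | C=C(Br)C[Si](C)(C)C | starting material
3 | [3-(trimethylsilyl)prop-1-en-2-yl]lithium | [Li]C(=C)C[Si](C)(C)C | intermediate (not isolated)
4 | rac-5-[(tert-butyldimethylsilyl)oxy]-2-[(trimethylsilyl)methyl]pent-1-en-3-ol | C=C(C[Si](C)(C)C)C(O)CCO[Si](C)(C)C(C)(C)C | intermediate
5 | triethyl orthoacetate | CC(OCC)(OCC)OCC | starting material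
6 | 1-ethoxyvinyl (ketene acetal) ether of 4 | C=C(OCC)OC(CCO[Si](C)(C)C(C)(C)C)C(=C)C[Si](C)(C)C | intermediate (not isolated)
7 | ethyl (4Z)-7-[(tert-butyldimethylsilyl)oxy]-4-[(trimethylsilyl)methyl]hept-4-enoate | CCOC(=O)CC/C(C[Si](C)(C)C)=C/CCO[Si](C)(C)C(C)(C)C | intermediate
8 | (4Z)-7-[(tert-butyldimethylsilyl)oxy]-4-[(trimethylsilyl)methyl]hept-4-enal | O=CCC/C(C[Si](C)(C)C)=C/CCO[Si](C)(C)C(C)(C)C | intermediate
9 | isopropenylmagnesium bromide | C=C(C)[Mg]Br | starting material
10 | rac-(6Z)-9-[(tert-butyldimethylsilyl)oxy]-2-methyl-6-[(trimethylsilyl)methyl]nona-1,6-dien-3-ol | C=C(C)C(O)CC/C(C[Si](C)(C)C)=C/CCO[Si](C)(C)C(C)(C)C | intermediate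
11 | 1-ethoxyvinyl (ketene acetal) ether of 10 | C=C(OCC)OC(CC/C(C[Si](C)(C)C)=C/CCO[Si](C)(C)C(C)(C)C)C(C)=C | intermediate (not isolated)
12 | ethyl (4E,8Z)-11-[(tert-butyldimethylsilyl)oxy]-4-methyl-8-[(trimethylsilyl)methyl]undeca-4,8-dienoate | CCOC(=O)CC/C(C)=C/CC/C(C[Si](C)(C)C)=C/CCO[Si](C)(C)C(C)(C)C | intermediate
13 | (4E,8Z)-11-[(tert-butyldimethylsilyl)oxy]-4-methyl-8-[(trimethylsilyl)methyl]undeca-4,8-dienal | O=CCC/C(C)=C/CC/C(C[Si](C)(C)C)=C/CCO[Si](C)(C)C(C)(C)C | intermediate
14 | (2R,4E,8Z)-11-[(tert-butyldimethylsilyl)oxy]-2-chloro-4-methyl-8-[(trimethylsilyl)methyl]undeca-4,8-dienal | O=C[C@H](Cl)C/C(C)=C/CC/C(C[Si](C)(C)C)=C/CCO[Si](C)(C)C(C)(C)C | intermediate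
15 | isopropyldiphenylsulfonium tetrafluoroborate | CC(C)[S+](c1ccccc1)c1ccccc1.F[B-](F)(F)F | starting material
16 | diphenylsulfonium isopropylide | C[C-](C)[S+](c1ccccc1)c1ccccc1 | intermediate (not isolated)
17 | (3S)-3-[(1R,3E,7Z)-10-[(tert-butyldimethylsilyl)oxy]-1-chloro-3-methyl-7-[(trimethylsilyl)methyl]deca-3,7-dien-1-yl]-2,2-dimethyloxirane | CC1(C)O[C@@H]1[C@H](Cl)C/C(C)=C/CC/C(C[Si](C)(C)C)=C/CCO[Si](C)(C)C(C)(C)C | intermediate
18 | (3R,4R,6E,10Z)-13-[(tert-butyldimethylsilyl)oxy]-2,4-dichloro-2,6-dimethyl-10-[(trimethylsilyl)methyl]trideca-6,10-dien-3-ol | CC(C)(Cl)[C@H](O)[C@H](Cl)C/C(C)=C/CC/C(C[Si](C)(C)C)=C/CCO[Si](C)(C)C(C)(C)C | intermediate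
19 | (3R,4R,6E,10Z)-13-[(tert-butyldimethylsilyl)oxy]-2,4-dichloro-2,6-dimethyl-10-[(trimethylsilyl)methyl]trideca-6,10-dien-3-yl trifluoromethanesulfonate | CC(C)(Cl)[C@H](OS(=O)(=O)C(F)(F)F)[C@H](Cl)C/C(C)=C/CC/C(C[Si](C)(C)C)=C/CCO[Si](C)(C)C(C)(C)C | intermediate (not isolated)
20 | 2,2-dimethyl-3-[(1R,3E,7Z)-10-[(tert-butyldimethylsilyl)oxy]-1-chloro-3-methyl-7-[(trimethylsilyl)methyl]deca-3,7-dien-1-yl]chloriranium triflate (ring CH configured as C3 of 21) | CC1(C)[Cl+][C@H]1[C@H](Cl)C/C(C)=C/CC/C(C[Si](C)(C)C)=C/CCO[Si](C)(C)C(C)(C)C.[O-]S(=O)(=O)C(F)(F)F | intermediate (not isolated)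
21 | (2R,3R,5R,9S,10R)-12-[(tert-butyldimethylsilyl)oxy]-2α,3β-dichloro-13,14,15,16-tetranorlabd-8(17)-ene | C=C1CC[C@H]2C(C)(C)[C@@H](Cl)[C@H](Cl)C[C@]2(C)[C@H]1CCO[Si](C)(C)C(C)(C)C | intermediate
22 | (2R,3R,5R,7R,9R,10R)-12-[(tert-butyldimethylsilyl)oxy]-2α,3β-dichloro-13,14,15,16-tetranorlabd-8(17)-en-7α-ol | C=C1[C@H](O)C[C@H]2C(C)(C)[C@@H](Cl)[C@H](Cl)C[C@]2(C)[C@H]1CCO[Si](C)(C)C(C)(C)C | intermediate
23 | (2R,3R,5R,7S,9R,10R)-12-[(tert-butyldimethylsilyl)oxy]-2α,3β-dichloro-13,14,15,16-tetranorlabd-8(17)-en-7β-yl acetate | C=C1[C@@H](OC(C)=O)C[C@H]2C(C)(C)[C@@H](Cl)[C@H](Cl)C[C@]2(C)[C@H]1CCO[Si](C)(C)C(C)(C)C | intermediate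
24 | (2R,3R,5R,7S,9R,10R)-7β-acetoxy-2α,3β-dichloro-13,14,15,16-tetranorlabd-8(17)-en-12-ol | C=C1[C@@H](OC(C)=O)C[C@H]2C(C)(C)[C@@H](Cl)[C@H](Cl)C[C@]2(C)[C@H]1CCO | intermediate
25 | (2R,3R,5R,7S,9R,10R)-7β-acetoxy-2α,3β-dichloro-13,14,15,16-tetranorlabd-8(17)-en-12-al | C=C1[C@@H](OC(C)=O)C[C@H]2C(C)(C)[C@@H](Cl)[C@H](Cl)C[C@]2(C)[C@H]1CC=O | intermediate
26 | (R)-4-benzyl-2-oxazolidinone | O=C1N[C@H](Cc2ccccc2)CO1 | starting material
27 | 3-cyanopropanoic acid | N#CCCC(=O)O | starting material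
28 | 3-cyanopropanoic pivalic anhydride | N#CCCC(=O)OC(=O)C(C)(C)C | intermediate (not isolated)
29 | (4R)-4-benzyl-3-(3-cyanopropanoyl)oxazolidin-2-one | N#CCCC(=O)N1[C@H](Cc2ccccc2)COC1=O | intermediate
30 | (Z)-di-n-butylboron enolate of 29 | N#CC/C=C(\OB(CCCC)CCCC)N1[C@H](Cc2ccccc2)COC1=O | intermediate (not isolated)
31 | (4R)-4-benzyl-3-[(2R,3S)-2-(cyanomethyl)-3-hydroxy-4-(7β-acetoxy-2α,3β-dichloro-11,12,13,14,15,16-hexanorlabd-8(17)-en-9-yl)butanoyl]oxazolidin-2-one (12S,13R in labdane numbering) | C=C1[C@@H](OC(C)=O)C[C@H]2C(C)(C)[C@@H](Cl)[C@H](Cl)C[C@]2(C)[C@H]1C[C@H](O)[C@@H](CC#N)C(=O)N1[C@H](Cc2ccccc2)COC1=O | intermediate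
32 | primary amide from hydration of the nitrile of 31 | C=C1[C@@H](OC(C)=O)C[C@H]2C(C)(C)[C@@H](Cl)[C@H](Cl)C[C@]2(C)[C@H]1C[C@H](O)[C@@H](CC(N)=O)C(=O)N1[C@H](Cc2ccccc2)COC1=O | intermediate (not isolated)
33 | Haterumaimide A, (2R,3R,5R,7S,9R,10R,12S,13R)-7β-acetoxy-2α,3β-dichloro-12-hydroxylabd-8(17)-ene-15,16-dicarboximide | C=C1[C@@H](OC(C)=O)C[C@H]2C(C)(C)[C@@H](Cl)[C@H](Cl)C[C@]2(C)[C@H]1C[C@H](O)[C@H]1CC(=O)NC1=O | target

**Step count**

Total: 17 steps. Longest linear sequence: 16 (steps 1–14, 16, 17); step 15 is a one-step side branch.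

**Three steps most likely to fail**

Step 10 (chloronium bicyclization). The cation may lose a methyl proton (E1) before ring A closes, ionization may be slow because C3 is flanked by two C–Cl bonds, and acid may protodesilylate the terminator. The fallback separates the substitution at C3 from the ring formation. It sets out from epoxide 17: Ph3PCl2 in CH2Cl2 (0 °C → rt) opens the epoxide at the tertiary carbon and replaces the C3 oxygen by chloride with inversion, giving (3S,4R,6E,10Z)-13-[(tert-butyldimethylsilyl)oxy]-2,3,4-trichloro-2,6-dimethyl-10-[(trimethylsilyl)methyl]trideca-6,10-diene F1. Catalytic SnCl4 in CH2Cl2 at −78 °C then ionizes the tertiary C–Cl bond (assisted by the C3 chlorine), and the same chair–chair cascade terminated by the allylsilane returns to the route at 21, replacing steps 9 and 10.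

Step 8 (ylide epoxidation of the α-chloroaldehyde). The basic ylide may enolize or epimerize 14, and the anti:syn ratio may be modest. The fallback sets out from 14: Cornforth-controlled 1,2-addition of CH2=C(CH3)MgBr (9) in THF at −78 °C gives the allylic anti-chlorohydrin (3S,4R,6E,10Z)-13-[(tert-butyldimethylsilyl)oxy]-4-chloro-2,6-dimethyl-10-[(trimethylsilyl)methyl]trideca-1,6,10-trien-3-ol F2. Radical Markovnikov hydrochlorination of its 1,1-disubstituted alkene (Co(BF4)2·6H2O with a salicylaldimine ligand, TsCl, PhSiH3, t-BuOOH, EtOH), which hydrogen-atom transfer reaches faster than the trisubstituted alkenes, puts chlorine on C4 and comes back to the route at 18, replacing steps 8 and 9.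

Step 12 (Mitsunobu inversion at C7). Acetate may attack C17 (SN2') or the activated alcohol may eliminate to a diene. The fallback sets out from 22: Dess–Martin oxidation gives the enone (2R,3R,5R,9R,10R)-12-[(tert-butyldimethylsilyl)oxy]-2α,3β-dichloro-13,14,15,16-tetranorlabd-8(17)-en-7-one F3. Reduction with NaBH4/CeCl3·7H2O in MeOH at −78 °C (axial hydride delivery on the α face) gives the equatorial alcohol (2R,3R,5R,7S,9R,10R)-12-[(tert-butyldimethylsilyl)oxy]-2α,3β-dichloro-13,14,15,16-tetranorlabd-8(17)-en-7β-ol F4, and Ac2O/DMAP/pyridine returns to the route at 23.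

**Further compounds**

F1 | step 10 | (3S,4R,6E,10Z)-13-[(tert-butyldimethylsilyl)oxy]-2,3,4-trichloro-2,6-dimethyl-10-[(trimethylsilyl)methyl]trideca-6,10-diene | CC(C)(Cl)[C@@H](Cl)[C@H](Cl)C/C(C)=C/CC/C(C[Si](C)(C)C)=C/CCO[Si](C)(C)C(C)(C)C
F2 | step 8 | (3S,4R,6E,10Z)-13-[(tert-butyldimethylsilyl)oxy]-4-chloro-2,6-dimethyl-10-[(trimethylsilyl)methyl]trideca-1,6,10-trien-3-ol | C=C(C)[C@H](O)[C@H](Cl)C/C(C)=C/CC/C(C[Si](C)(C)C)=C/CCO[Si](C)(C)C(C)(C)C
F3 | step 12 | (2R,3R,5R,9R,10R)-12-[(tert-butyldimethylsilyl)oxy]-2α,3β-dichloro-13,14,15,16-tetranorlabd-8(17)-en-7-one | C=C1C(=O)C[C@H]2C(C)(C)[C@@H](Cl)[C@H](Cl)C[C@]2(C)[C@H]1CCO[Si](C)(C)C(C)(C)C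
F4 | step 12 | (2R,3R,5R,7S,9R,10R)-12-[(tert-butyldimethylsilyl)oxy]-2α,3β-dichloro-13,14,15,16-tetranorlabd-8(17)-en-7β-ol | C=C1[C@@H](O)C[C@H]2C(C)(C)[C@@H](Cl)[C@H](Cl)C[C@]2(C)[C@H]1CCO[Si](C)(C)C(C)(C)C
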